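The data stem from a simulated flask for an exercise; noise was put on by code.

Look for what sets the rate before ranking these flasks.

| flask | electrophile | nucleophile | free base | remark | time |
|---|---|---|---|---|---|
| alpha | 0.50 M | 0.50 M | 0.75 M | run made earlier |  |
| theta | 1 M | 0.50 M | 0.75 M | run made earlier |  |
| birch | 0.50 M | 0.500 M | 0.750 M | everything together in a closed stirred flask, run for 5.0 h | 5.0 h |
| ash | 0.50 M | 0.500 M (fed, over 5.00 h) | 0.750 M | all but nucleophile at the start; nucleophile goes in evenly over 5.00 h, the run ends at 5.0 h | 5.0 h |
| alder | 0.50 M | 0.500 M | 0.750 M | one stirred flow tank at steady state, fed with the mixture as stated, mean residence time 15.0 h |  |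
| larch | 0.50 M | 0.500 M | 0.750 M | one stirred flow tank at steady state, fed with the mixture as stated, mean residence time 5.0 h |  |

- alpha (time / h: target / %): 0.417: 5.0; 1.00: 10.7; 2.00: 17.9; 3.00: 21.6
- theta (time / min: target / %): 12.0: 2.7; 30.0: 6.0; 60.0: 10.6; 90.0: 13.6

(readings scatter by 0.5 percentage points)

* the set-up with the highest amount of target at the outlet or at the end, in percent of the electrophile put in ("none" if the first two lie within 2 percentage points) (birch / ash / alder / larch / none)
* amount of target at the outlet or at the end, in percent of the electrophile put in, birch
* amount of target at the outlet or at the end, in percent of the electrophile put in, ash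
* amount of target at the outlet or at the end, in percent of the electrophile put in, alder
* amount of target at the outlet or at the end, in percent of the electrophile put in, larch

- the stated concentrations are those of everything mixed, before any reaction; amounts are the same in each set-up
- the feed brings no volume worth counting
- the earlier runs were made in a closed, stirred flask

Dividing the earliest reading of each run by its time gives the share of electrophile turned per hour: 0.120 h⁻¹ in alpha. At that share, theta, with twice the electrophile and the same c(nucleophile), should read 2.40% at its first time; it reads 2.7%, inside the scatter of 0.5 percentage points. So the rate reads as first order in electrophile. Alpha and theta hold c(nucleophile) and c(free base) equal and say nothing of either, so first order in c(nucleophile) is my assumption, and on it c(nucleophile) is the concentration to follow. Theta's own share is 0.135 h⁻¹, the mean is 0.127 h⁻¹, and this gives 5.44 h, the half-life of electrophile at the charged c(nucleophile), which on that assumption stretches as c(nucleophile) falls.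

Now turn the question round: what must hold for closed birch to beat alder? By my reckoning, with equal charges falling together, birch reacts 38.9% of its electrophile, alder 49.2% and larch 30.6%. Birch therefore leads only if alder keeps as target less than 0.791 of the share birch keeps. Alpha's last reading stands at 0.781 of the same reckoning at 3.00 h, so target does go somewhere, but the readings stop before showing where that loss ends. I put alder ahead, with larch and ash behind birch.

The forecast chose birch, with 25.3% for birch, 18% for ash, 14.1% for alder and 17.1% for larch, noting that “flow tanks depend most on the assumed mechanism”. The flasks give 29.0% in birch, 19.2% in ash, 32.0% in alder and 22.3% in larch, so the best is alder.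

    acid set free + free base ⇌ salt of the base, settled at all times (K = 660 M⁻¹)
    target ⇌ isomer of the product (K = 0.450, k = 0.150 h⁻¹)
    electrophile + nucleophile → acid set free + target (k = 0.280 M⁻¹ h⁻¹)
    nucleophile + acid set free ⇌ protonated nucleophile, settled at all times (K = 1600 M⁻¹)

In birch at 5.00 h, nucleophile stands at 45.8% of its charge, which stretches the carried half-life to 11.9 h, against 11 h for the step itself. Birch makes target 4.49 times faster than it uses it up at 1.74 h, and still 2.43 times faster at 5.00 h. On the same assumption, a flask like birch with 2.0 M of nucleophile shortens the half-life to 1.36 h, leaving 7.82% of the electrophile at 5.00 h; computed, it holds 13% of electrophile and 66.1% of target.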